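## Analysis of the target

Target 25 is a C–C linked biflavonoid. A flavan-3-ol (ring A with 7-OH, pyran ring C, catechol ring B on C2) is bonded through C4 to C2' of the pyrogallol ring E, and ring E is also the 2-aryl group of a 3,7-dihydroxy-4H-chromen-4-one whose benzo ring is ring D. The only stereocentres are the three contiguous carbons of ring C: C2 (R), C3 (S) and C4 (S). The C2 aryl, the C3 hydroxyl and the C4 aryl are each trans to their neighbour (2,3-trans, 3,4-trans), so the two aryl groups are cis and all three substituents can be equatorial. The molecule carries eight phenols (an oxidation-prone pyrogallol and catechol among them) and a flavonol enol; in ring C the benzylic C2–O1 ether and the doubly benzylic C4–H ionise under strong protic or Lewis acid. The phenols therefore have to travel as benzyl ethers, which leave by neutral hydrogenolysis, and not as methyl ethers. Ring A has no 5-oxygen, so the common chiral-pool flavan-3-ols do not map onto it and the absolute configuration must be created. The hardest point is C4: a tertiary, doubly benzylic carbon inside the all-trans triad, bonded to a ring E carbon flanked by the C3' oxygen and by C1', which carries the flavonol. The strategy rests on one feature: C2 of ring C is an aldehyde-level carbon lying between O1 and C3. If the ring A phenol and ring E are first joined through a 1,1-diarylethene whose two alkene carbons are the future C4 and C3, the ring B aldehyde can be inserted between the phenol oxygen and the alkene terminus; this closes ring C, makes C2 the only new stereocentre, and leaves a C3=C4 double bond that takes up H and OH syn, anti to the C2 aryl.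

## Retrosynthetic reasoning

25 from 24. The eight O–benzyl bonds are cut last. Hydrogenolysis is neutral, so neither C2–O1 nor C4–H of ring C is put at risk, and the air-sensitive polyphenol appears only in the final flask.

24 from 22, and 22 from 19 and 21. The pyranone O1–C2 bond and the C3–O bond of the flavonol are cut back to the 2'-hydroxychalcone 22. Ring D has no oxygen ortho to its carbonyl, which is the case in which oxidative chalcone cyclisation gives flavonols and not aurones, and the 3-hydroxyl comes with the ring closure. Cutting the enone double bond of 22 gives aldehyde 19 and acetophenone 21; 21 is the 4-O-benzyl ether of commercial 20. The forward condensation must tolerate an aldehyde with one bulky ortho substituent.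

19 from 17, and 17 from 16. The formyl carbon on C1' of ring E is traced to the bromine of 17, so a robust halogen serves as placeholder for the flavonol through all earlier steps. The C3 oxygen is benzylated (16 to 17) before the aldehyde exists, because a free C3–OH and the C1' aldehyde would close a six-membered lactol (O–C3–C4–C2'–C1'–CHO).

16 from 14. The C3–O and C4–H bonds are removed to give the 4-aryl-2H-chromene 14. Only a concerted syn addition puts OH on C3 and H on C4 on the same face; any stepwise delivery of hydride to a C4 cation would come anti to the C3 oxygen and give the 3,4-cis isomer. Hydroboration–oxidation anti to the C2 aryl therefore relays the single stereocentre of 14 to the whole triad.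

14 from 11 and 12 (key disconnection). O1–C2 and C2–C3 are cut, which removes the ring B aldehyde 12 from between the phenol oxygen and the alkene terminus of 11. This is the only place where ring C can be opened so that the congested C4–ring E bond is already present in a simple, achiral, planar precursor. The forward reaction has to form two bonds, close ring C, and set C2 in the absolute sense under a chiral Brønsted acid. Regiochemistry needs no control, because the CH2 terminus of 11 is the only nucleophilic carbon that can reach the electrophile.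

11 from 10, 10 from 8, 8 from 7, and 7 from 3 (through 6) and 5. The phenol of 11 is released from its allyl ether 10 under neutral conditions. The alkene CH2 of 10 is cut back to ketone 8 (methyl addition, dehydration). The C4–C2' bond is cut at the benzhydrol 7, where it forms as an aryllithium adding to an unhindered aldehyde, the stage at which the crowding around ring E costs least. The lithiated carbon of 6 is the position between bromine and benzyloxy of 3, so the ring E substitution pattern is fixed by the starting bromide.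

3 from 2, 2 from 1, and 5 from 4. These are protecting-group adjustments on commercial materials: methyl is exchanged for benzyl on ring E at the outset, and the ring A phenol is masked as an allyl ether that is orthogonal to benzyl.

## Alternatives that were turned down

Alternative 1: The disconnection is at O1–C8a and C4–C4a of the flavonol, so ring D arrives as an aryne and the rest as the ring E arylpropiolic acid A1, 3-{3,4,5-tris(benzyloxy)-2-[(2R,3S,4S)-3,7-bis(benzyloxy)-2-[3,4-bis(benzyloxy)phenyl]chroman-4-yl]phenyl}prop-2-ynoic acid. In the forward step CsF unmasks the silyl triflate A2 to the chloro-aryne A3. The carboxylate of A1 adds through oxygen to the aryne carbon remote from chlorine, and the aryl anion takes over the acyl group to give the o-hydroxyaryl ynone A4.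
- For: it is convergent and nearly neutral, and it avoids strongly basic condensation and oxidation on a hindered aldehyde. On mildness of the ring D assembly it is at least as good as the chosen end game.
- Against: the new chemistry is spent on ring D, the one ring available from the commodity acetophenone 20 by classical steps. It needs a chlorine on A2 solely to steer the addition, which must be installed and later removed. A4 leads to a flavone, so C3 must still be hydroxylated. The ynone closure must be 6-endo and not 5-exo. A1 already contains the full stereotriad and the crowded C4–C2' bond, about which this plan says nothing.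
- Comparison: the chosen route makes ring D in two classical steps that bring the 3-hydroxyl with them, and puts its one uncertain step where the real difficulty lies, in ring C.

Alternative 2: The disconnection is ring E itself, at C2'–C3' and C1'–C6'. The precursors are the alkyne A5, in which a two-carbon unit links flavan C4 to flavonol C2, and 3,4-bis(benzyloxy)furan A6. A [4+2] cycloaddition across the alkyne, followed by acid opening of the oxygen bridge and aromatisation, gives the C3' phenol A7.
- For: it sidesteps the crowding at C4–C2', because a slim alkynyl group is easy to place on C4 trans to the C3 oxygen and the arene is grown afterwards. On this point it is stronger than the chosen route.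
- Against: an internal alkyne flanked by a tertiary propargylic centre is a poor dienophile, furan cycloadditions are reversible, and the electron-rich A6 is labile. The bridge must open so that oxygen stays on C3' and not on C6', a choice between two similarly stabilised cations. The acid needed for that opening acts on a molecule whose C2 and C4 ionise easily. The stereotriad still has to be made separately, so the step count is higher.
- Comparison: the chosen route meets the crowding early, in a simple carbonyl addition, and has no regiochemical question on ring E because all three oxygens and the bromine come from 3.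

Alternative 3: The disconnection is at O1–C2 and C3–C4 of ring C. A chiral phosphoric acid dehydrates the o-hydroxybenzhydrol A8 to the ring A o-quinone methide A9, which adds the (E)-enol pivalate A10 of the ring B arylacetaldehyde in a [4+2] cycloaddition to give the all-trans pivalate A11.
- For: ring C and all three stereocentres are made in one step, with no diarylethene, no hydroboration and no separate C3 protection. A8 is the deallylated analogue of 7. On step economy and convergence it is stronger than the chosen route, by about four steps.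
- Against: A10 carries two donors that polarise its alkene in opposite senses. The aryl group favours the required C3–C4 bond, the acyloxy group the reverse, and an enol ester is a weak nucleophile. The methide carbon of A9 bears the di-ortho-substituted ring E, so its geometry and the endo/exo preference, which together fix C4 against C3, are hard to predict. One transition state must control three relative and one absolute relationship, and a stepwise cationic path would scramble the 2,3-relationship.
- Comparison: the chosen route asks its uncertain step for one stereocentre only, has a single possible regiochemistry, and obtains C3 and C4 from a stereospecific syn addition whose outcome follows from the mechanism.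

Key step: step 8

Assumption: the sense of induction of the confined acid in step 8 cannot be derived with confidence; whichever antipode delivers the 2S chromene is to be used.

Remark: chromene 14 is 2S by the sequence rules although its C2 has the same spatial arrangement as C2 (R) of 16–25, because the sp2 carbon C3 ranks below the aryl group.

## Route

Step 1
Reactants: 1 trimethyl ether 5-bromo-1,2,3-trimethoxybenzene
Product: 2 triol 5-bromobenzene-1,2,3-triol
Conditions: BBr3 (3.5 equiv), CH2Cl2, −78 °C → rt; then H2O
Reagents that add atoms: none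
Why: Lewis-acid cleavage of aryl methyl ethers (BBr3 demethylation); the aryl bromide is inert, and the methyl groups must be exchanged now because no demethylation would spare the flavan later.

Step 2
Reactants: 2 triol 5-bromobenzene-1,2,3-triol
Product: 3 tribenzyl ether 5-bromo-1,2,3-tris(benzyloxy)benzene
Conditions: BnBr (3.3 equiv), K2CO3, DMF, rt, under N2
Reagents that add atoms: benzyl bromide, BrCc1ccccc1
Why: Williamson ether synthesis; benzyl ethers should survive bases, organometallics, borane and the acid catalyst and leave by hydrogenolysis, and exclusion of air protects the pyrogallol until it is capped.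

Step 3
Reactants: 4 salicylaldehyde 4-(benzyloxy)-2-hydroxybenzaldehyde
Product: 5 allyl ether 2-(allyloxy)-4-(benzyloxy)benzaldehyde
Conditions: allyl bromide (1.2 equiv), K2CO3, DMF, rt
Reagents that add atoms: allyl bromide, C=CCBr
Why: Williamson O-allylation masks the phenol through the organometallic and oxidation steps; allyl is orthogonal to benzyl and, unlike acetal-type groups, its removal releases no aldehyde that could enter a Prins reaction with the diarylethene.

Step 4
Reactants: 3 tribenzyl ether 5-bromo-1,2,3-tris(benzyloxy)benzene; 5 allyl ether 2-(allyloxy)-4-(benzyloxy)benzaldehyde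
Product: 7 benzhydrol racemic [2-(allyloxy)-4-(benzyloxy)phenyl][6-bromo-2,3,4-tris(benzyloxy)phenyl]methanol, via aryllithium 6 (not isolated)
Conditions: LiN(iPr)2 (1.1 equiv), THF, −78 °C, 1 h; then 5, −78 °C; H2O
Reagents that add atoms: none
Why: Directed ortho-lithiation at the C–H flanked by bromine and benzyloxy, the most acidic ring position; the amide base does not exchange bromine, and at −78 °C aryllithium 6 should persist long enough for 1,2-addition to the aldehyde. The carbinol centre is formed racemic and is erased in step 5.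

Step 5
Reactants: 7 benzhydrol racemic [2-(allyloxy)-4-(benzyloxy)phenyl][6-bromo-2,3,4-tris(benzyloxy)phenyl]methanol
Product: 8 benzophenone [2-(allyloxy)-4-(benzyloxy)phenyl][6-bromo-2,3,4-tris(benzyloxy)phenyl]methanone
Conditions: Dess–Martin periodinane (1.5 equiv), NaHCO3, CH2Cl2, 0 °C → rt
Reagents that add atoms: none
Why: Dess–Martin oxidation of a secondary bis-benzylic alcohol under buffered conditions that leave the allyl and benzyl ethers and the bromide untouched.

Step 6
Reactants: 8 benzophenone [2-(allyloxy)-4-(benzyloxy)phenyl][6-bromo-2,3,4-tris(benzyloxy)phenyl]methanone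
Product: 10 diarylethene 2-(allyloxy)-4-(benzyloxy)-1-{1-[6-bromo-2,3,4-tris(benzyloxy)phenyl]ethenyl}benzene, via tertiary carbinol 9 (not isolated)
Conditions: MeMgBr (2 equiv), THF, 0 °C → rt; H2O; then TsOH·H2O (5 mol%), toluene, 40 °C
Reagents that add atoms: methylmagnesium bromide, C[Mg]Br
Why: Grignard 1,2-addition to a non-enolisable ketone (the small methyl nucleophile tolerates the three ortho substituents and does not exchange with the aryl bromide), then acid-catalysed E1 dehydration of the tertiary bis-benzylic carbinol, whose only β-hydrogens are on the methyl group, so a single alkene can form.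

Step 7
Reactants: 10 diarylethene 2-(allyloxy)-4-(benzyloxy)-1-{1-[6-bromo-2,3,4-tris(benzyloxy)phenyl]ethenyl}benzene
Product: 11 vinylphenol 5-(benzyloxy)-2-{1-[6-bromo-2,3,4-tris(benzyloxy)phenyl]ethenyl}phenol
Conditions: Pd(PPh3)4 (5 mol%), morpholine (5 equiv), THF, rt
Reagents that add atoms: none
Why: Tsuji–Trost-type deallylation: zerovalent palladium ionises the allyl aryl ether to a π-allyl complex that morpholine captures. The conditions are neutral, so the acid-sensitive diarylethene is not protonated, and the hindered, electron-rich aryl bromide should not undergo oxidative addition at room temperature.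

Step 8
Reactants: 11 vinylphenol 5-(benzyloxy)-2-{1-[6-bromo-2,3,4-tris(benzyloxy)phenyl]ethenyl}phenol; 12 aldehyde 3,4-bis(benzyloxy)benzaldehyde
Product: 14 chromene (2S)-7-(benzyloxy)-2-[3,4-bis(benzyloxy)phenyl]-4-[6-bromo-2,3,4-tris(benzyloxy)phenyl]-2H-chromene, via hemiacetal 13 (not isolated)
Conditions: imidodiphosphorimidate acid [two homochiral 3,3'-bis(3,5-bis(trifluoromethyl)phenyl)-BINOL phosphoryl units, P=N–SO2CF3 groups] (5 mol%, with the catalyst enantiomer chosen to give (2S)-14), 12 (1.2 equiv), 5 Å MS, CHCl3, −20 °C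
Reagents that add atoms: none
Why: Proposed new method: the acid condenses phenol 11 with aldehyde 12 through hemiacetal 13 to an O-aryl oxocarbenium ion (O1–C2) held as a contact ion pair with the confined chiral anion; the unsubstituted alkene terminus, made nucleophilic by the para benzyloxy group of ring A, attacks C2 in a 6-endo-trig Prins closure of ring C (C2–C3), and the tertiary bis-benzylic C4 cation then loses a C3 proton to the anion, giving the 2H-chromene and returning the acid. The closest known reaction types are catalytic asymmetric Prins and oxa-Pictet–Spengler cyclisations with confined imidodiphosphate-type acids and the racemic acid-promoted condensation of 2-vinylphenols with aldehydes to 2H-chromenes; the enantioselective union of the two on a 2-(1-arylvinyl)phenol is what is new. The one new stereocentre, C2, is set in the C–C bond-forming step by the chiral counter-anion, which distinguishes the two faces of the oxocarbenium ion inside its pocket. Regiochemistry needs no control, since only the CH2 terminus can attack and closure through C4 would give a four-membered ring. The selectivity actually demanded is chemoselectivity: protonation of the alkene and its capture as a 1,3-benzodioxine are reversible, whereas loss of water and of the C3 proton make chromene formation irreversible, so material should drain to 14. Molecular sieves and low temperature are meant to limit re-ionisation of the C2–O1 bond of the product; the bromide and the benzyl ethers are inert to the catalyst.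

Step 9
Reactants: 14 chromene (2S)-7-(benzyloxy)-2-[3,4-bis(benzyloxy)phenyl]-4-[6-bromo-2,3,4-tris(benzyloxy)phenyl]-2H-chromene
Product: 16 flavan-3-ol (2R,3S,4S)-7-(benzyloxy)-2-[3,4-bis(benzyloxy)phenyl]-4-[6-bromo-2,3,4-tris(benzyloxy)phenyl]chroman-3-ol, via alkylborane 15 (not isolated)
Conditions: BH3·THF (4 equiv), THF, 0 °C → rt; then NaOH (3 M), H2O2 (30%), 0 °C → rt
Reagents that add atoms: hydrogen peroxide, OO
Why: Hydroboration–oxidation: H and B add syn across C3=C4 with boron on the less substituted C3 (C4, the diaryl-substituted carbon, is also the electronically disfavoured site for boron), from the face anti to the C2 aryl. Oxidation with retention places 3-OH trans to the C2 aryl and cis to the new C4–H, so ring E ends trans to the hydroxyl and the all-trans (2R,3S,4S) triad results.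

Step 10
Reactants: 16 flavan-3-ol (2R,3S,4S)-7-(benzyloxy)-2-[3,4-bis(benzyloxy)phenyl]-4-[6-bromo-2,3,4-tris(benzyloxy)phenyl]chroman-3-ol
Product: 17 benzyl ether (2R,3S,4S)-3,7-bis(benzyloxy)-2-[3,4-bis(benzyloxy)phenyl]-4-[6-bromo-2,3,4-tris(benzyloxy)phenyl]chromane
Conditions: NaH (1.5 equiv), BnBr (1.5 equiv), n-Bu4NI (cat.), DMF, 0 °C → rt
Reagents that add atoms: benzyl bromide, BrCc1ccccc1
Why: Williamson etherification of the secondary alcohol; capping C3–OH prevents lactol formation with the aldehyde of step 11 and keeps the final deprotection a single hydrogenolysis. No phenol is free, so base cannot open ring C.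

Step 11
Reactants: 17 benzyl ether (2R,3S,4S)-3,7-bis(benzyloxy)-2-[3,4-bis(benzyloxy)phenyl]-4-[6-bromo-2,3,4-tris(benzyloxy)phenyl]chromane
Product: 19 aldehyde 3,4,5-tris(benzyloxy)-2-[(2R,3S,4S)-3,7-bis(benzyloxy)-2-[3,4-bis(benzyloxy)phenyl]chroman-4-yl]benzaldehyde, via aryllithium 18 (not isolated)
Conditions: n-BuLi (1.2 equiv), THF, −78 °C, 10 min; then DMF (5 equiv), −78 → 0 °C; H2O
Reagents that add atoms: N,N-dimethylformamide, CN(C)C=O
Why: Bromine–lithium exchange, faster at −78 °C than deprotonation of C4–H or of the benzylic CH2 groups, followed by Bouveault formylation of aryllithium 18; this installs the carbon that becomes C2 of the flavonol.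

Step 12
Reactants: 20 acetophenone 2,4-dihydroxyacetophenone
Product: 21 benzyl ether 1-[4-(benzyloxy)-2-hydroxyphenyl]ethan-1-one
Conditions: BnBr (1.05 equiv), K2CO3, acetone, reflux
Reagents that add atoms: benzyl bromide, BrCc1ccccc1
Why: Selective Williamson benzylation of the 4-OH; the 2-OH is hydrogen-bonded to the carbonyl and much less nucleophilic, and it is needed free for the ring closure of step 14.

Step 13
Reactants: 19 aldehyde 3,4,5-tris(benzyloxy)-2-[(2R,3S,4S)-3,7-bis(benzyloxy)-2-[3,4-bis(benzyloxy)phenyl]chroman-4-yl]benzaldehyde; 21 benzyl ether 1-[4-(benzyloxy)-2-hydroxyphenyl]ethan-1-one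
Product: 22 chalcone (E)-1-[4-(benzyloxy)-2-hydroxyphenyl]-3-{3,4,5-tris(benzyloxy)-2-[(2R,3S,4S)-3,7-bis(benzyloxy)-2-[3,4-bis(benzyloxy)phenyl]chroman-4-yl]phenyl}prop-2-en-1-one
Conditions: KOH (aq, 50%), EtOH/THF, rt
Reagents that add atoms: none
Why: Claisen–Schmidt condensation (crossed aldol, then E1cB dehydration) gives the E enone; aldehyde 19 cannot enolise and no stereocentre of the flavan is α to a carbonyl, so the triad is not at risk.

Step 14
Reactants: 22 chalcone (E)-1-[4-(benzyloxy)-2-hydroxyphenyl]-3-{3,4,5-tris(benzyloxy)-2-[(2R,3S,4S)-3,7-bis(benzyloxy)-2-[3,4-bis(benzyloxy)phenyl]chroman-4-yl]phenyl}prop-2-en-1-one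
Product: 24 flavonol 7-(benzyloxy)-3-hydroxy-2-{3,4,5-tris(benzyloxy)-2-[(2R,3S,4S)-3,7-bis(benzyloxy)-2-[3,4-bis(benzyloxy)phenyl]chroman-4-yl]phenyl}-4H-chromen-4-one, via dihydroflavonol 23 (not isolated)
Conditions: H2O2 (30%, excess), NaOH (aq), MeOH/THF, 0 °C → rt
Reagents that add atoms: hydrogen peroxide, OO
Why: Algar–Flynn–Oyamada oxidation: the phenoxide closes onto the β-carbon while alkaline peroxide oxygenates C3, and dihydroflavonol 23 is oxidised on to the flavonol in the same flask. Ring D has no substituent ortho to the carbonyl, the situation that favours flavonol over aurone.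

Step 15
Reactants: 24 flavonol 7-(benzyloxy)-3-hydroxy-2-{3,4,5-tris(benzyloxy)-2-[(2R,3S,4S)-3,7-bis(benzyloxy)-2-[3,4-bis(benzyloxy)phenyl]chroman-4-yl]phenyl}-4H-chromen-4-one
Product: 25 target 2-{2-[(2R,3S,4S)-2-(3,4-dihydroxyphenyl)-3,7-dihydroxychroman-4-yl]-3,4,5-trihydroxyphenyl}-3,7-dihydroxy-4H-chromen-4-one
Conditions: H2 (1 atm), Pd(OH)2/C, THF/MeOH, rt; filtration under argon
Reagents that add atoms: none
Why: Catalytic hydrogenolysis should cleave all eight benzyl ethers (seven aryl, one alkyl) under neutral conditions that neither ionise C2 or C4 nor reduce the flavonol enone; the polyphenol is handled under inert gas.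

## Compound list

1 | 5-bromo-1,2,3-trimethoxybenzene | COc1cc(Br)cc(OC)c1OC | starting material
2 | 5-bromobenzene-1,2,3-triol | Oc1cc(Br)cc(O)c1O | intermediate
3 | 5-bromo-1,2,3-tris(benzyloxy)benzene | Brc1cc(OCc2ccccc2)c(OCc2ccccc2)c(OCc2ccccc2)c1 | intermediate
4 | 4-(benzyloxy)-2-hydroxybenzaldehyde | O=Cc1ccc(OCc2ccccc2)cc1O | starting material
5 | 2-(allyloxy)-4-(benzyloxy)benzaldehyde | O=Cc1ccc(OCc2ccccc2)cc1OCC=C | intermediate
6 | [6-bromo-2,3,4-tris(benzyloxy)phenyl]lithium | [Li]c1c(Br)cc(OCc2ccccc2)c(OCc2ccccc2)c1OCc1ccccc1 | intermediate (not isolated)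
7 | racemic [2-(allyloxy)-4-(benzyloxy)phenyl][6-bromo-2,3,4-tris(benzyloxy)phenyl]methanol | OC(c1ccc(OCc2ccccc2)cc1OCC=C)c1c(Br)cc(OCc2ccccc2)c(OCc2ccccc2)c1OCc1ccccc1 | intermediate
8 | [2-(allyloxy)-4-(benzyloxy)phenyl][6-bromo-2,3,4-tris(benzyloxy)phenyl]methanone | O=C(c1ccc(OCc2ccccc2)cc1OCC=C)c1c(Br)cc(OCc2ccccc2)c(OCc2ccccc2)c1OCc1ccccc1 | intermediate
9 | racemic 1-[2-(allyloxy)-4-(benzyloxy)phenyl]-1-[6-bromo-2,3,4-tris(benzyloxy)phenyl]ethan-1-ol | CC(O)(c1ccc(OCc2ccccc2)cc1OCC=C)c1c(Br)cc(OCc2ccccc2)c(OCc2ccccc2)c1OCc1ccccc1 | intermediate (not isolated)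
10 | 2-(allyloxy)-4-(benzyloxy)-1-{1-[6-bromo-2,3,4-tris(benzyloxy)phenyl]ethenyl}benzene | C=C(c1ccc(OCc2ccccc2)cc1OCC=C)c1c(Br)cc(OCc2ccccc2)c(OCc2ccccc2)c1OCc1ccccc1 | intermediate
11 | 5-(benzyloxy)-2-{1-[6-bromo-2,3,4-tris(benzyloxy)phenyl]ethenyl}phenol | C=C(c1ccc(OCc2ccccc2)cc1O)c1c(Br)cc(OCc2ccccc2)c(OCc2ccccc2)c1OCc1ccccc1 | intermediate
12 | 3,4-bis(benzyloxy)benzaldehyde | O=Cc1ccc(OCc2ccccc2)c(OCc2ccccc2)c1 | starting material
13 | [3,4-bis(benzyloxy)phenyl](5-(benzyloxy)-2-{1-[6-bromo-2,3,4-tris(benzyloxy)phenyl]ethenyl}phenoxy)methanol (hemiacetal, carbinol centre undefined) | C=C(c1ccc(OCc2ccccc2)cc1OC(O)c1ccc(OCc2ccccc2)c(OCc2ccccc2)c1)c1c(Br)cc(OCc2ccccc2)c(OCc2ccccc2)c1OCc1ccccc1 | intermediate (not isolated)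
14 | (2S)-7-(benzyloxy)-2-[3,4-bis(benzyloxy)phenyl]-4-[6-bromo-2,3,4-tris(benzyloxy)phenyl]-2H-chromene | Brc1cc(OCc2ccccc2)c(OCc2ccccc2)c(OCc2ccccc2)c1C1=C[C@@H](c2ccc(OCc3ccccc3)c(OCc3ccccc3)c2)Oc2cc(OCc3ccccc3)ccc12 | intermediate
15 | [(2S,3S,4S)-7-(benzyloxy)-2-[3,4-bis(benzyloxy)phenyl]-4-[6-bromo-2,3,4-tris(benzyloxy)phenyl]chroman-3-yl]borane (same spatial arrangement as 16) | Brc1cc(OCc2ccccc2)c(OCc2ccccc2)c(OCc2ccccc2)c1[C@@H]1c2ccc(OCc3ccccc3)cc2O[C@H](c2ccc(OCc3ccccc3)c(OCc3ccccc3)c2)[C@H]1B | intermediate (not isolated)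
16 | (2R,3S,4S)-7-(benzyloxy)-2-[3,4-bis(benzyloxy)phenyl]-4-[6-bromo-2,3,4-tris(benzyloxy)phenyl]chroman-3-ol | Brc1cc(OCc2ccccc2)c(OCc2ccccc2)c(OCc2ccccc2)c1[C@@H]1c2ccc(OCc3ccccc3)cc2O[C@H](c2ccc(OCc3ccccc3)c(OCc3ccccc3)c2)[C@H]1O | intermediate
17 | (2R,3S,4S)-3,7-bis(benzyloxy)-2-[3,4-bis(benzyloxy)phenyl]-4-[6-bromo-2,3,4-tris(benzyloxy)phenyl]chromane | Brc1cc(OCc2ccccc2)c(OCc2ccccc2)c(OCc2ccccc2)c1[C@@H]1c2ccc(OCc3ccccc3)cc2O[C@H](c2ccc(OCc3ccccc3)c(OCc3ccccc3)c2)[C@H]1OCc1ccccc1 | intermediate
18 | {3,4,5-tris(benzyloxy)-2-[(2R,3S,4S)-3,7-bis(benzyloxy)-2-[3,4-bis(benzyloxy)phenyl]chroman-4-yl]phenyl}lithium | [Li]c1cc(OCc2ccccc2)c(OCc2ccccc2)c(OCc2ccccc2)c1[C@@H]1c2ccc(OCc3ccccc3)cc2O[C@H](c2ccc(OCc3ccccc3)c(OCc3ccccc3)c2)[C@H]1OCc1ccccc1 | intermediate (not isolated)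
19 | 3,4,5-tris(benzyloxy)-2-[(2R,3S,4S)-3,7-bis(benzyloxy)-2-[3,4-bis(benzyloxy)phenyl]chroman-4-yl]benzaldehyde | O=Cc1cc(OCc2ccccc2)c(OCc2ccccc2)c(OCc2ccccc2)c1[C@@H]1c2ccc(OCc3ccccc3)cc2O[C@H](c2ccc(OCc3ccccc3)c(OCc3ccccc3)c2)[C@H]1OCc1ccccc1 | intermediate
20 | 2,4-dihydroxyacetophenone | CC(=O)c1ccc(O)cc1O | starting material
21 | 1-[4-(benzyloxy)-2-hydroxyphenyl]ethan-1-one | CC(=O)c1ccc(OCc2ccccc2)cc1O | intermediate
22 | (E)-1-[4-(benzyloxy)-2-hydroxyphenyl]-3-{3,4,5-tris(benzyloxy)-2-[(2R,3S,4S)-3,7-bis(benzyloxy)-2-[3,4-bis(benzyloxy)phenyl]chroman-4-yl]phenyl}prop-2-en-1-one | O=C(/C=C/c1cc(OCc2ccccc2)c(OCc2ccccc2)c(OCc2ccccc2)c1[C@@H]1c2ccc(OCc3ccccc3)cc2O[C@H](c2ccc(OCc3ccccc3)c(OCc3ccccc3)c2)[C@H]1OCc1ccccc1)c1ccc(OCc2ccccc2)cc1O | intermediate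
23 | 7-(benzyloxy)-3-hydroxy-2-{3,4,5-tris(benzyloxy)-2-[(2R,3S,4S)-3,7-bis(benzyloxy)-2-[3,4-bis(benzyloxy)phenyl]chroman-4-yl]phenyl}chroman-4-one (the two new centres are left undefined; both are removed on oxidation) | O=C1C(O)C(c2cc(OCc3ccccc3)c(OCc3ccccc3)c(OCc3ccccc3)c2[C@@H]2c3ccc(OCc4ccccc4)cc3O[C@H](c3ccc(OCc4ccccc4)c(OCc4ccccc4)c3)[C@H]2OCc2ccccc2)Oc2cc(OCc3ccccc3)ccc12 | intermediate (not isolated)
24 | 7-(benzyloxy)-3-hydroxy-2-{3,4,5-tris(benzyloxy)-2-[(2R,3S,4S)-3,7-bis(benzyloxy)-2-[3,4-bis(benzyloxy)phenyl]chroman-4-yl]phenyl}-4H-chromen-4-one | O=c1c(O)c(-c2cc(OCc3ccccc3)c(OCc3ccccc3)c(OCc3ccccc3)c2[C@@H]2c3ccc(OCc4ccccc4)cc3O[C@H](c3ccc(OCc4ccccc4)c(OCc4ccccc4)c3)[C@H]2OCc2ccccc2)oc2cc(OCc3ccccc3)ccc12 | intermediate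
25 | 2-{2-[(2R,3S,4S)-2-(3,4-dihydroxyphenyl)-3,7-dihydroxychroman-4-yl]-3,4,5-trihydroxyphenyl}-3,7-dihydroxy-4H-chromen-4-one | O=c1c(O)c(-c2cc(O)c(O)c(O)c2[C@@H]2c3ccc(O)cc3O[C@H](c3ccc(O)c(O)c3)[C@H]2O)oc2cc(O)ccc12 | target

## Step count and risk

Total step count: 15. Longest linear sequence: 13 steps (from 1 through steps 1, 2, 4–11 and 13–15 to 25); steps 3 and 12 are side branches.

Least certain steps:

1. Step 8 (key step, proposed new method). The electron-rich aldehyde 12 is a weak electrophile and the O-aryl oxocarbenium ion is high in energy. Protonation of the diarylethene (dimerisation, Friedel–Crafts capture) or hydroxyalkylation of ring A para to the phenol may therefore outrun ring closure. The product may also re-ionise at C2–O1 under the acid, which would erode enantiopurity, and the catalyst pocket may not discriminate the two faces of the ion well enough. Fallback with known chemistry, setting out from 21, 12 and 3 and returning at 14: Claisen–Schmidt condensation of 21 with 12 (KOH, EtOH) should give the 2'-hydroxychalcone (E)-1-[4-(benzyloxy)-2-hydroxyphenyl]-3-[3,4-bis(benzyloxy)phenyl]prop-2-en-1-one F1. Excess aryllithium 6, generated from 3 as in step 4, adds to its carbonyl at −78 °C to give the tertiary allylic alcohol racemic (E)-1-[4-(benzyloxy)-2-hydroxyphenyl]-3-[3,4-bis(benzyloxy)phenyl]-1-[6-bromo-2,3,4-tris(benzyloxy)phenyl]prop-2-en-1-ol F2. A chiral N-triflylphosphoramide, 3,3'-bis(2,4,6-triisopropylphenyl)-BINOL N-(trifluoromethanesulfonyl)phosphoramide of the enantiomeric series that gives the 2S chromene, in toluene at low temperature then ionises F2 to the triaryl allyl cation as a chiral contact ion pair, and the phenol closes onto the ring B terminus (asymmetric intramolecular allylic substitution, an established type of entry to 2,4-diaryl-2H-chromenes), giving 14.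

2. Step 4. The ortho-bromo aryllithium 6 may lose LiBr to an aryne before it meets the aldehyde, or the amide base may deprotonate a benzylic OCH2 group and start a Wittig rearrangement. Both arise because the carbanion sits next to a leaving group on a ring carrying three benzyl ethers. Fallback from 3, returning at 7: bromination of 3 with NBS in MeCN should give 1,2-dibromo-3,4,5-tris(benzyloxy)benzene F3. Bromine–magnesium exchange with i-PrMgCl·LiCl (THF, −40 °C) is expected at the bromine flanked by benzyloxy, which is chelation-assisted and gives the more stabilised carbanion, to form [6-bromo-2,3,4-tris(benzyloxy)phenyl]magnesium chloride F4. This is far less prone to elimination than 6 and adds to 5 to give 7.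

3. Step 9. Facial discrimination may be incomplete, or addition may be slow, because ring E stands perpendicular to the alkene with bromine on one face and benzyloxy on the other near C4, while the directing C2 aryl is remote from C4. Stepwise hydration routes are no remedy, since hydride delivery to a C4 cation would come anti to the C3 oxygen and give the 3,4-cis isomer. Fallback from 14, returning at 16: reagent-controlled hydroboration with monoisopinocampheylborane, a chiral borane made for trisubstituted aryl alkenes. The antipode whose preference reinforces attack anti to the C2 aryl is used. The dialkylborane (isopinocampheyl)[(2S,3S,4S)-7-(benzyloxy)-2-[3,4-bis(benzyloxy)phenyl]-4-[6-bromo-2,3,4-tris(benzyloxy)phenyl]chroman-3-yl]borane F5 is oxidised in the same flask (NaOH, H2O2) to 16.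

4. Step 11. The aryllithium 18 may be quenched by proton transfer from the triply activated C4–H or from a benzylic OCH2 before it is formylated, or exchange at the hindered bromide may be incomplete. Fallback from 17, returning at 19: Suzuki–Miyaura vinylation (K[CH2=CHBF3], Pd(OAc)2, SPhos, K3PO4, toluene/H2O, 80 °C) should give (2R,3S,4S)-3,7-bis(benzyloxy)-2-[3,4-bis(benzyloxy)phenyl]-4-[2,3,4-tris(benzyloxy)-6-ethenylphenyl]chromane F6 without any carbanion. Lemieux–Johnson cleavage (OsO4 cat., NaIO4, 2,6-lutidine, dioxane/H2O) then gives 19.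

5. Step 14. The bulky ortho substituent on ring E may slow attack of the phenoxide on the β-carbon, so that closure through the α-carbon (aurone formation) or stalling before the final oxidation takes over. Fallback from 22, returning at 24: oxidative cyclisation of 22 with catalytic I2 in DMSO at about 120 °C should give the flavone 7-(benzyloxy)-2-{3,4,5-tris(benzyloxy)-2-[(2R,3S,4S)-3,7-bis(benzyloxy)-2-[3,4-bis(benzyloxy)phenyl]chroman-4-yl]phenyl}-4H-chromen-4-one F7. Its C2=C3 bond is then epoxidised with dimethyldioxirane (acetone/CH2Cl2, 0 °C), and acid-catalysed opening of the epoxide delivers the 3-hydroxyflavone 24.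

## Further compounds

F1 | step 8 | (E)-1-[4-(benzyloxy)-2-hydroxyphenyl]-3-[3,4-bis(benzyloxy)phenyl]prop-2-en-1-one | O=C(/C=C/c1ccc(OCc2ccccc2)c(OCc2ccccc2)c1)c1ccc(OCc2ccccc2)cc1O
F2 | step 8 | racemic (E)-1-[4-(benzyloxy)-2-hydroxyphenyl]-3-[3,4-bis(benzyloxy)phenyl]-1-[6-bromo-2,3,4-tris(benzyloxy)phenyl]prop-2-en-1-ol | OC(/C=C/c1ccc(OCc2ccccc2)c(OCc2ccccc2)c1)(c1ccc(OCc2ccccc2)cc1O)c1c(Br)cc(OCc2ccccc2)c(OCc2ccccc2)c1OCc1ccccc1
F3 | step 4 | 1,2-dibromo-3,4,5-tris(benzyloxy)benzene | Brc1cc(OCc2ccccc2)c(OCc2ccccc2)c(OCc2ccccc2)c1Br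
F4 | step 4 | [6-bromo-2,3,4-tris(benzyloxy)phenyl]magnesium chloride | Cl[Mg]c1c(Br)cc(OCc2ccccc2)c(OCc2ccccc2)c1OCc1ccccc1
F5 | step 9 | (isopinocampheyl)[(2S,3S,4S)-7-(benzyloxy)-2-[3,4-bis(benzyloxy)phenyl]-4-[6-bromo-2,3,4-tris(benzyloxy)phenyl]chroman-3-yl]borane (configuration of the isopinocampheyl group not encoded in the SMILES) | Brc1cc(OCc2ccccc2)c(OCc2ccccc2)c(OCc2ccccc2)c1[C@@H]1c2ccc(OCc3ccccc3)cc2O[C@H](c2ccc(OCc3ccccc3)c(OCc3ccccc3)c2)[C@H]1BC1CC2CC(C1C)C2(C)C
F6 | step 11 | (2R,3S,4S)-3,7-bis(benzyloxy)-2-[3,4-bis(benzyloxy)phenyl]-4-[2,3,4-tris(benzyloxy)-6-ethenylphenyl]chromane | C=Cc1cc(OCc2ccccc2)c(OCc2ccccc2)c(OCc2ccccc2)c1[C@@H]1c2ccc(OCc3ccccc3)cc2O[C@H](c2ccc(OCc3ccccc3)c(OCc3ccccc3)c2)[C@H]1OCc1ccccc1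
F7 | step 14 | 7-(benzyloxy)-2-{3,4,5-tris(benzyloxy)-2-[(2R,3S,4S)-3,7-bis(benzyloxy)-2-[3,4-bis(benzyloxy)phenyl]chroman-4-yl]phenyl}-4H-chromen-4-one | O=c1cc(-c2cc(OCc3ccccc3)c(OCc3ccccc3)c(OCc3ccccc3)c2[C@@H]2c3ccc(OCc4ccccc4)cc3O[C@H](c3ccc(OCc4ccccc4)c(OCc4ccccc4)c3)[C@H]2OCc2ccccc2)oc2cc(OCc3ccccc3)ccc12
A1 | alternative 1 | 3-{3,4,5-tris(benzyloxy)-2-[(2R,3S,4S)-3,7-bis(benzyloxy)-2-[3,4-bis(benzyloxy)phenyl]chroman-4-yl]phenyl}prop-2-ynoic acid | OC(=O)C#Cc1cc(OCc2ccccc2)c(OCc2ccccc2)c(OCc2ccccc2)c1[C@@H]1c2ccc(OCc3ccccc3)cc2O[C@H](c2ccc(OCc3ccccc3)c(OCc3ccccc3)c2)[C@H]1OCc1ccccc1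
A2 | alternative 1 | 5-(benzyloxy)-3-chloro-2-(trimethylsilyl)phenyl trifluoromethanesulfonate | C[Si](C)(C)c1c(Cl)cc(OCc2ccccc2)cc1OS(=O)(=O)C(F)(F)F
A3 | alternative 1 | 5-(benzyloxy)-3-chloro-1,2-didehydrobenzene | ClC1=CC(OCc2ccccc2)=CC#C1
A4 | alternative 1 | 1-[4-(benzyloxy)-2-chloro-6-hydroxyphenyl]-3-{3,4,5-tris(benzyloxy)-2-[(2R,3S,4S)-3,7-bis(benzyloxy)-2-[3,4-bis(benzyloxy)phenyl]chroman-4-yl]phenyl}prop-2-yn-1-one | O=C(C#Cc1cc(OCc2ccccc2)c(OCc2ccccc2)c(OCc2ccccc2)c1[C@@H]1c2ccc(OCc3ccccc3)cc2O[C@H](c2ccc(OCc3ccccc3)c(OCc3ccccc3)c2)[C@H]1OCc1ccccc1)c1c(Cl)cc(OCc2ccccc2)cc1O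
A5 | alternative 2 | 3,7-bis(benzyloxy)-2-{[(2R,3S,4R)-3,7-bis(benzyloxy)-2-[3,4-bis(benzyloxy)phenyl]chroman-4-yl]ethynyl}-4H-chromen-4-one | O=c1c(OCc2ccccc2)c(C#C[C@@H]2c3ccc(OCc4ccccc4)cc3O[C@H](c3ccc(OCc4ccccc4)c(OCc4ccccc4)c3)[C@H]2OCc2ccccc2)oc2cc(OCc3ccccc3)ccc12
A6 | alternative 2 | 3,4-bis(benzyloxy)furan | O(Cc1ccccc1)c1cocc1OCc1ccccc1
A7 | alternative 2 | 3,7-bis(benzyloxy)-2-{4,5-bis(benzyloxy)-3-hydroxy-2-[(2R,3S,4S)-3,7-bis(benzyloxy)-2-[3,4-bis(benzyloxy)phenyl]chroman-4-yl]phenyl}-4H-chromen-4-one | O=c1c(OCc2ccccc2)c(-c2cc(OCc3ccccc3)c(OCc3ccccc3)c(O)c2[C@@H]2c3ccc(OCc4ccccc4)cc3O[C@H](c3ccc(OCc4ccccc4)c(OCc4ccccc4)c3)[C@H]2OCc2ccccc2)oc2cc(OCc3ccccc3)ccc12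
A8 | alternative 3 | racemic [4-(benzyloxy)-2-hydroxyphenyl][6-bromo-2,3,4-tris(benzyloxy)phenyl]methanol | OC(c1ccc(OCc2ccccc2)cc1O)c1c(Br)cc(OCc2ccccc2)c(OCc2ccccc2)c1OCc1ccccc1
A9 | alternative 3 | 3-(benzyloxy)-6-{[6-bromo-2,3,4-tris(benzyloxy)phenyl]methylidene}cyclohexa-2,4-dien-1-one (alkene geometry undefined) | O=C1C=C(OCc2ccccc2)C=CC1=Cc1c(Br)cc(OCc2ccccc2)c(OCc2ccccc2)c1OCc1ccccc1
A10 | alternative 3 | (E)-2-[3,4-bis(benzyloxy)phenyl]ethenyl 2,2-dimethylpropanoate | CC(C)(C)C(=O)O/C=C/c1ccc(OCc2ccccc2)c(OCc2ccccc2)c1
A11 | alternative 3 | (2R,3S,4S)-7-(benzyloxy)-2-[3,4-bis(benzyloxy)phenyl]-4-[6-bromo-2,3,4-tris(benzyloxy)phenyl]chroman-3-yl 2,2-dimethylpropanoate | Brc1cc(OCc2ccccc2)c(OCc2ccccc2)c(OCc2ccccc2)c1[C@@H]1c2ccc(OCc3ccccc3)cc2O[C@H](c2ccc(OCc3ccccc3)c(OCc3ccccc3)c2)[C@H]1OC(=O)C(C)(C)C
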